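**Plan**

- Retrosynthesis: ring A has its OH (C1), the chain (C3) and the aryl ether oxygen (C5) mutually meta, which is the pattern a 3-alkylcyclobutenone and a terminal ynol ether deliver. Cutting C1–C6 and C4–C5 therefore opens ring A and the 21-membered ring together and leads back to a cyclobutenone tethered to an aryl ethynyl ether.
- Further cuts: the O–C≡C unit (phenol + trichloroethylene), the four-membered ring (terminal alkyne + dichloroketene), the aryl–CH2 bond (B-alkyl Suzuki coupling) and one chain C–C bond (Grignard coupling).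
- Forward: ring B is bought as a salicylaldehyde and the C16 chain is attached. The phenol is then unveiled and dichlorovinylated, and the cyclobutenone is built on the alkyne. The enone is masked as a silylated cyclobutenol while n-BuLi makes the ynol ether, then restored.
- Ring A and the macrocycle then form in one thermal step, and BBr3 frees the two ring B hydroxyls.
- Stereochemistry: the target is achiral. The stereo elements met on the way (E enol ether in 13–18, racemic carbinol in 17–22, racemic sp3 carbon in 25) are all erased.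

Key step: step 14

Remark: ring A carries C1 (OH), C3 (chain) and C5 (ether O); ring B carries B1 (ether O), B3 (OH), B5 (chain) and B6 (OH). Compounds 4 and 5 are assumed to be commercial.

**Route**

Step 1
Reactants: 1 2-hydroxy-5-methoxybenzaldehyde
Product: 2 3-bromo-2-hydroxy-5-methoxybenzaldehyde
Conditions: Br2, NaOAc, AcOH, rt
Reagents that add atoms: bromine, BrBr
Why: Electrophilic aromatic bromination, in which the free phenol directs to C3, its only open ortho position (para is blocked by OMe).

Step 2
Reactants: 2 3-bromo-2-hydroxy-5-methoxybenzaldehyde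
Product: 3 3-bromo-2,5-dimethoxybenzaldehyde
Conditions: MeI, K2CO3, DMF, rt
Reagents that add atoms: iodomethane, CI
Why: Williamson O-methylation of the phenoxide; the aldehyde is kept as a masked phenol that also activates the aryl bromide for coupling.

Step 3
Reactants: 4 (5-chloropent-1-yn-1-yl)trimethylsilane; 5 11-bromoundec-1-ene
Product: 7 trimethyl(hexadec-15-en-1-yn-1-yl)silane, via Grignard reagent 6 (not isolated)
Conditions: Mg, I2 (cat.), THF, reflux; then 5, Li2CuCl4 (3 mol %), THF, −10 °C → rt
Reagents that add atoms: none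
Why: Grignard formation from the primary chloride and Kochi-type copper-catalysed sp3–sp3 coupling with the primary bromide; the silyl cap removes the acidic alkyne proton and the terminal alkene is inert.

Step 4
Reactants: 7 trimethyl(hexadec-15-en-1-yn-1-yl)silane; 3 3-bromo-2,5-dimethoxybenzaldehyde
Product: 9 3-[16-(trimethylsilyl)hexadec-15-yn-1-yl]-2,5-dimethoxybenzaldehyde, via B-alkyl-9-BBN adduct 8 (not isolated)
Conditions: 9-BBN (0.95 equiv), THF, 0 °C → rt; then 3, Pd(dppf)Cl2 (5 mol %), K3PO4 (aq.), DMF/THF, 50 °C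
Reagents that add atoms: none
Why: 9-BBN adds anti-Markovnikov to the terminal alkene much faster than to the silylated alkyne, and the B-alkyl Suzuki–Miyaura coupling then transfers the primary alkyl group to the aryl bromide; no B–H is left to reduce the aldehyde.

Step 5
Reactants: 9 3-[16-(trimethylsilyl)hexadec-15-yn-1-yl]-2,5-dimethoxybenzaldehyde
Product: 11 3-(hexadec-15-yn-1-yl)-2,5-dimethoxyphenol, via aryl formate 10 (not isolated)
Conditions: mCPBA, CH2Cl2, 0 °C → rt; then K2CO3 (cat.), MeOH, rt
Reagents that add atoms: mCPBA, O=C(OO)c1cccc(Cl)c1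
Why: Baeyer–Villiger (Dakin-type) oxidation of the electron-rich benzaldehyde with aryl migration gives the formate, and carbonate-catalysed methanolysis then frees the phenol and cleaves the alkynyl C–Si bond in the same operation.

Step 6
Reactants: 11 3-(hexadec-15-yn-1-yl)-2,5-dimethoxyphenol; 12 trichloroethylene
Product: 13 1-{[(E)-1,2-dichloroethenyl]oxy}-3-(hexadec-15-yn-1-yl)-2,5-dimethoxybenzene
Conditions: K2CO3, DMF, 70 °C
Reagents that add atoms: none
Why: Base-mediated O-dichlorovinylation of a phenol (elimination of 12 to dichloroacetylene, then anti addition of the phenoxide) gives the E enol ether, a carrier of the later ynol ether that is stable to ketenes, zinc and weak acid.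

Step 7
Reactants: 13 1-{[(E)-1,2-dichloroethenyl]oxy}-3-(hexadec-15-yn-1-yl)-2,5-dimethoxybenzene; 14 trichloroacetyl chloride
Product: 15 4,4-dichloro-3-[14-(3-{[(E)-1,2-dichloroethenyl]oxy}-2,5-dimethoxyphenyl)tetradecyl]cyclobut-2-en-1-one
Conditions: Zn(Cu), Et2O/DME, rt, 14 added over 2 h
Reagents that add atoms: none
Why: [2+2] cycloaddition of dichloroketene (from zinc dechlorination of 14) with the terminal alkyne, the ketene carbonyl carbon bonding to the terminal CH so that the chain sits at C3; the chlorinated, trisubstituted enol ether and the arene are poor ketenophiles.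

Step 8
Reactants: 15 4,4-dichloro-3-[14-(3-{[(E)-1,2-dichloroethenyl]oxy}-2,5-dimethoxyphenyl)tetradecyl]cyclobut-2-en-1-one
Product: 16 3-[14-(3-{[(E)-1,2-dichloroethenyl]oxy}-2,5-dimethoxyphenyl)tetradecyl]cyclobut-2-en-1-one
Conditions: Zn, AcOH, TMEDA, EtOH, 0 °C → rt
Reagents that add atoms: none
Why: Zinc reduction of the α,α-dichloro ketone in buffered acetic acid is the standard dechlorination of dichloroketene–alkyne adducts and does not touch vinylic C–Cl bonds.

Step 9
Reactants: 16 3-[14-(3-{[(E)-1,2-dichloroethenyl]oxy}-2,5-dimethoxyphenyl)tetradecyl]cyclobut-2-en-1-one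
Product: 17 rac-3-[14-(3-{[(E)-1,2-dichloroethenyl]oxy}-2,5-dimethoxyphenyl)tetradecyl]cyclobut-2-en-1-ol
Conditions: NaBH4, CeCl3·7H2O, MeOH, −40 °C
Reagents that add atoms: none
Why: Luche 1,2-reduction masks the electrophilic enone as an allylic alcohol before the organolithium step; the carbinol centre forms as a racemate and is erased again in step 13.

Step 10
Reactants: 17 rac-3-[14-(3-{[(E)-1,2-dichloroethenyl]oxy}-2,5-dimethoxyphenyl)tetradecyl]cyclobut-2-en-1-ol
Product: 18 rac-triethyl({3-[14-(3-{[(E)-1,2-dichloroethenyl]oxy}-2,5-dimethoxyphenyl)tetradecyl]cyclobut-2-en-1-yl}oxy)silane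
Conditions: Et3SiCl, imidazole, CH2Cl2, 0 °C
Reagents that add atoms: chlorotriethylsilane, CC[Si](Cl)(CC)CC
Why: Standard silylation of a secondary alcohol, so that no alkoxide (prone to anion-accelerated opening of the cyclobutene) is present in step 11.

Step 11
Reactants: 18 rac-triethyl({3-[14-(3-{[(E)-1,2-dichloroethenyl]oxy}-2,5-dimethoxyphenyl)tetradecyl]cyclobut-2-en-1-yl}oxy)silane
Product: 21 rac-({3-[14-(3-ethynyloxy-2,5-dimethoxyphenyl)tetradecyl]cyclobut-2-en-1-yl}oxy)triethylsilane, via chloroethynyl ether 19 (not isolated), via lithium acetylide 20 (not isolated)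
Conditions: n-BuLi (2.5 equiv), THF, −78 → −40 °C; then MeOH, −78 °C
Reagents that add atoms: none
Why: The established conversion of aryl 1,2-dichlorovinyl ethers into ethynyl ethers (E2 loss of HCl, chlorine–lithium exchange, protonation); silyl ether, aryl methyl ethers and the trisubstituted cyclobutene tolerate n-BuLi at −78 °C.

Step 12
Reactants: 21 rac-({3-[14-(3-ethynyloxy-2,5-dimethoxyphenyl)tetradecyl]cyclobut-2-en-1-yl}oxy)triethylsilane
Product: 22 rac-3-[14-(3-ethynyloxy-2,5-dimethoxyphenyl)tetradecyl]cyclobut-2-en-1-ol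
Conditions: Bu4NF, AcOH (1:1), THF, 0 °C
Reagents that add atoms: none
Why: Fluoride cleavage of the triethylsilyl ether, buffered with acetic acid so that the cyclobutenol is released without a free alkoxide and the ynol ether sees neither base nor strong acid.

Step 13
Reactants: 22 rac-3-[14-(3-ethynyloxy-2,5-dimethoxyphenyl)tetradecyl]cyclobut-2-en-1-ol
Product: 23 3-[14-(3-ethynyloxy-2,5-dimethoxyphenyl)tetradecyl]cyclobut-2-en-1-one
Conditions: Dess–Martin periodinane, NaHCO3, CH2Cl2, 0 °C; used at once
Reagents that add atoms: none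
Why: Dess–Martin oxidation of the allylic alcohol under bicarbonate buffer restores the cyclobutenone under neutral conditions that an aryl ynol ether should tolerate, and removes the carbinol stereocentre.

Step 14
Reactants: 23 3-[14-(3-ethynyloxy-2,5-dimethoxyphenyl)tetradecyl]cyclobut-2-en-1-one
Product: 28 macrocyclic diaryl ether phenol (ring A formed; ring B as dimethyl ether), via vinylketene 24 (not isolated), via bicyclic vinylcyclobutenone 25 (not isolated), via dienylketene 26 (not isolated), via cyclohexadienone 27 (not isolated)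
Conditions: syringe-pump addition over 12 h to toluene at 80 °C (final 0.5 mM), then 110 °C, 4 h, argon
Reagents that add atoms: none
Why: Proposed new method: heating opens the cyclobutenone of 23 reversibly (4π electrocyclic) to vinylketene 24, whose ketene C=C adds the tethered aryl ethynyl ether in a [2+2] cycloaddition to the macrobicyclic vinylcyclobutenone 25, and a second 4π opening to dienylketene 26, 6π electrocyclization to dienone 27 and tautomerization give phenol 28. The closest known reaction type is the intermolecular Danheiser benzannulation of 3-alkylcyclobutenones with alkoxy- and siloxyalkynes to 5-alkylresorcinol monoethers; new here are the aryl ethynyl ether as ketenophile and the use of the annulation as a ring-closing event. The 21-membered ring closes in the ketene–alkyne [2+2] step, which forms C4–C5 and C1–C6, and ring A closes in the 6π electrocyclization, which re-forms the C1–C2 bond broken when the cyclobutenone opened. No stereocentre is created in 28, the sp3 carbon of 25 being racemic and then aromatized. The step needs one regiochemistry and cyclization over oligomerization: the polarized ynol ether bonds through its nucleophilic terminal CH to the ketene carbonyl carbon, which places OH, chain and aryloxy 1,3,5, while slow addition at high dilution and the low stationary concentration of 24 favour intramolecular capture. An aryl ynol ether has no C–H β to oxygen on the aryl side, so the retro-ene loss of ketene that limits alkyl ynol ethers at this temperature is not available.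

Step 15
Reactants: 28 macrocyclic diaryl ether phenol (ring B as dimethyl ether)
Product: 29 CNP0393720.0 (target)
Conditions: BBr3 (6 equiv), CH2Cl2, −78 °C → rt; then MeOH/H2O, argon
Reagents that add atoms: none
Why: Lewis-acid cleavage of the two aryl methyl ethers with BBr3, to which the diaryl ether and the alkyl chain are inert; work-up under argon guards the aryloxyhydroquinone against oxidation to the quinone.

**Compound list**

1 | 2-hydroxy-5-methoxybenzaldehyde | COc1ccc(O)c(C=O)c1 | starting material
2 | 3-bromo-2-hydroxy-5-methoxybenzaldehyde | COc1cc(Br)c(O)c(C=O)c1 | intermediate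
3 | 3-bromo-2,5-dimethoxybenzaldehyde | COc1cc(Br)c(OC)c(C=O)c1 | intermediate
4 | (5-chloropent-1-yn-1-yl)trimethylsilane | C[Si](C)(C)C#CCCCCl | starting material
5 | 11-bromoundec-1-ene | C=CCCCCCCCCCBr | starting material
6 | [5-(trimethylsilyl)pent-4-yn-1-yl]magnesium chloride (formed in the flask) | C[Si](C)(C)C#CCCC[Mg]Cl | intermediate
7 | trimethyl(hexadec-15-en-1-yn-1-yl)silane | C=CCCCCCCCCCCCCC#C[Si](C)(C)C | intermediate
8 | 9-[16-(trimethylsilyl)hexadec-15-yn-1-yl]-9-borabicyclo[3.3.1]nonane (formed in the flask) | C[Si](C)(C)C#CCCCCCCCCCCCCCCB1C2CCCC1CCC2 | intermediate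
9 | 3-[16-(trimethylsilyl)hexadec-15-yn-1-yl]-2,5-dimethoxybenzaldehyde | COc1cc(CCCCCCCCCCCCCCC#C[Si](C)(C)C)c(OC)c(C=O)c1 | intermediate
10 | 3-[16-(trimethylsilyl)hexadec-15-yn-1-yl]-2,5-dimethoxyphenyl formate (formed in the flask) | COc1cc(CCCCCCCCCCCCCCC#C[Si](C)(C)C)c(OC)c(OC=O)c1 | intermediate
11 | 3-(hexadec-15-yn-1-yl)-2,5-dimethoxyphenol | COc1cc(CCCCCCCCCCCCCCC#C)c(OC)c(O)c1 | intermediate
12 | trichloroethylene | ClC=C(Cl)Cl | starting material
13 | 1-{[(E)-1,2-dichloroethenyl]oxy}-3-(hexadec-15-yn-1-yl)-2,5-dimethoxybenzene | COc1cc(CCCCCCCCCCCCCCC#C)c(OC)c(O/C(Cl)=C\Cl)c1 | intermediate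
14 | trichloroacetyl chloride | ClC(=O)C(Cl)(Cl)Cl | starting material
15 | 4,4-dichloro-3-[14-(3-{[(E)-1,2-dichloroethenyl]oxy}-2,5-dimethoxyphenyl)tetradecyl]cyclobut-2-en-1-one | COc1cc(CCCCCCCCCCCCCCC2=CC(=O)C2(Cl)Cl)c(OC)c(O/C(Cl)=C\Cl)c1 | intermediate
16 | 3-[14-(3-{[(E)-1,2-dichloroethenyl]oxy}-2,5-dimethoxyphenyl)tetradecyl]cyclobut-2-en-1-one | COc1cc(CCCCCCCCCCCCCCC2=CC(=O)C2)c(OC)c(O/C(Cl)=C\Cl)c1 | intermediate
17 | rac-3-[14-(3-{[(E)-1,2-dichloroethenyl]oxy}-2,5-dimethoxyphenyl)tetradecyl]cyclobut-2-en-1-ol | COc1cc(CCCCCCCCCCCCCCC2=CC(O)C2)c(OC)c(O/C(Cl)=C\Cl)c1 | intermediate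
18 | rac-triethylsilyl ether of 17 | COc1cc(CCCCCCCCCCCCCCC2=CC(O[Si](CC)(CC)CC)C2)c(OC)c(O/C(Cl)=C\Cl)c1 | intermediate
19 | rac-chloroethynyl aryl ether (triethylsilyl-protected cyclobutenol; formed in the flask) | COc1cc(CCCCCCCCCCCCCCC2=CC(O[Si](CC)(CC)CC)C2)c(OC)c(OC#CCl)c1 | intermediate
20 | rac-lithium aryloxyacetylide (triethylsilyl-protected cyclobutenol; formed in the flask) | COc1cc(CCCCCCCCCCCCCCC2=CC(O[Si](CC)(CC)CC)C2)c(OC)c(OC#C[Li])c1 | intermediate
21 | rac-({3-[14-(3-ethynyloxy-2,5-dimethoxyphenyl)tetradecyl]cyclobut-2-en-1-yl}oxy)triethylsilane | COc1cc(CCCCCCCCCCCCCCC2=CC(O[Si](CC)(CC)CC)C2)c(OC)c(OC#C)c1 | intermediate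
22 | rac-3-[14-(3-ethynyloxy-2,5-dimethoxyphenyl)tetradecyl]cyclobut-2-en-1-ol | COc1cc(CCCCCCCCCCCCCCC2=CC(O)C2)c(OC)c(OC#C)c1 | intermediate
23 | 3-[14-(3-ethynyloxy-2,5-dimethoxyphenyl)tetradecyl]cyclobut-2-en-1-one | COc1cc(CCCCCCCCCCCCCCC2=CC(=O)C2)c(OC)c(OC#C)c1 | intermediate
24 | 3-[14-(3-ethynyloxy-2,5-dimethoxyphenyl)tetradecyl]buta-1,3-dien-1-one (vinylketene; formed in the flask) | COc1cc(CCCCCCCCCCCCCCC(=C)C=C=O)c(OC)c(OC#C)c1 | intermediate
25 | racemic macrobicyclic 3-aryloxy-4-alkenylcyclobut-2-en-1-one (21-membered ring fused to the four-membered ring; formed in the flask) | COc1cc2c(OC)c(c1)CCCCCCCCCCCCCCC(=C)C1C(=O)C=C1O2 | intermediate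
26 | macrocyclic (E)-3-aryloxy-5-methylidene dienylketene (formed in the flask) | COc1cc2c(OC)c(c1)CCCCCCCCCCCCCCC(=C)/C=C(\C=C=O)O2 | intermediate
27 | macrocyclic 3-aryloxy-5-alkylcyclohexa-2,4-dien-1-one (formed in the flask) | COc1cc2c(OC)c(c1)CCCCCCCCCCCCCCC1=CC(=CC(=O)C1)O2 | intermediate
28 | macrocyclic diaryl ether with ring A as free phenol and ring B as dimethyl ether | Oc1cc2cc(c1)Oc1cc(OC)cc(c1OC)CCCCCCCCCCCCCC2 | intermediate
29 | CNP0393720.0 | Oc1cc2cc(c1)Oc1cc(O)cc(c1O)CCCCCCCCCCCCCC2 | target

**Count**

Total steps: 15. Longest linear sequence: 14 steps (steps 1, 2 and 4–15); step 3 prepares the chain fragment.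

**Steps most likely to fail**

Step 14. Intermolecular capture of the vinylketene by the ynol ether of a second molecule, or polymerization of the ynol ether before the cyclobutenone opens, may outrun the 21-membered ring closure. The fallback buys ring A and closes the macrocycle by known reactions, setting out from 3 and rejoining the route at 29. Baeyer–Villiger oxidation of 3 (mCPBA) would give 3-bromo-2,5-dimethoxyphenyl formate F1, and methanolysis (K2CO3, MeOH) 3-bromo-2,5-dimethoxyphenol F2. Ullmann coupling with commercial 1-bromo-3-iodo-5-methoxybenzene (CuI, picolinic acid, K3PO4, DMSO, 80 °C; the iodide reacts before either bromide) would give 1-bromo-3-(3-bromo-5-methoxyphenoxy)-2,5-dimethoxybenzene F3. Double Negishi coupling with oct-7-enylzinc bromide (Pd(OAc)2, SPhos, THF) would give the bis(oct-7-enyl) diaryl ether F4. Ring-closing metathesis at high dilution with the second-generation Grubbs catalyst (H2IMes)(PCy3)Cl2Ru=CHPh would close the 21-membered ring as the cycloalkene F5 (E/Z mixture). Hydrogenation (H2, Pd/C) would give the saturated trimethyl ether F6, and BBr3 would cleave all three methyl ethers to 29.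

Step 7. Conversion of the unactivated alkyne by dichloroketene may be slow, and the zinc chloride formed may damage the enol ether or the electron-rich arene. The fallback builds the four-membered ring with a keteniminium salt instead, setting out from 13 and rejoining at 16. N,N-Dimethylacetamide, Tf2O and 2,4,6-collidine in refluxing 1,2-dichloroethane would add to the terminal alkyne (Ghosez cycloaddition) to give the cyclobuteniminium triflate F7. Aqueous NaHCO3 hydrolysis would give 16 directly, without a dechlorination step.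

Step 12. Any alkoxide formed on desilylation may trigger anion-accelerated electrocyclic opening of the cyclobutene, and the acetic acid buffer may add to the ynol ether. The fallback masks the ketone at its own oxidation level, setting out from 16 and rejoining at 23. Noyori ketalization (1,2-bis(trimethylsilyloxy)ethane, Me3SiOTf cat., CH2Cl2, −78 °C) would give the dioxolane F8. n-BuLi as in step 11 would pass through the chloroethynyl ether F9 and the lithium acetylide F10 to the ethynyl ether ketal F11. Mild hydrolysis (PPTS, wet acetone), much faster for an allylic ketal than hydration of an aryl ynol ether, would give 23.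

**Further compounds**

F1 | step 14 | 3-bromo-2,5-dimethoxyphenyl formate | COc1cc(Br)c(OC)c(OC=O)c1
F2 | step 14 | 3-bromo-2,5-dimethoxyphenol | COc1cc(O)c(OC)c(Br)c1
F3 | step 14 | 1-bromo-3-(3-bromo-5-methoxyphenoxy)-2,5-dimethoxybenzene | COc1cc(Br)cc(c1)Oc1cc(OC)cc(Br)c1OC
F4 | step 14 | 2,5-dimethoxy-1-[3-methoxy-5-(oct-7-en-1-yl)phenoxy]-3-(oct-7-en-1-yl)benzene | COc1cc(CCCCCCC=C)cc(c1)Oc1cc(OC)cc(CCCCCCC=C)c1OC
F5 | step 14 | 21-membered macrocyclic alkene, trimethyl ether (E/Z mixture) | COc1cc2cc(c1)Oc1cc(OC)cc(c1OC)CCCCCCC=CCCCCCC2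
F6 | step 14 | saturated macrocycle, trimethyl ether of the target | COc1cc2cc(c1)Oc1cc(OC)cc(c1OC)CCCCCCCCCCCCCC2
F7 | step 7 | N,N-dimethyl-3-[14-(3-{[(E)-1,2-dichloroethenyl]oxy}-2,5-dimethoxyphenyl)tetradecyl]cyclobut-2-en-1-iminium triflate | COc1cc(CCCCCCCCCCCCCCC2=CC(=[N+](C)C)C2)c(OC)c(O/C(Cl)=C\Cl)c1.[O-]S(=O)(=O)C(F)(F)F
F8 | step 12 | ethylene ketal of 16 (5,8-dioxaspiro[3.4]oct-1-ene with the chain at C2) | COc1cc(CCCCCCCCCCCCCCC2=CC3(C2)OCCO3)c(OC)c(O/C(Cl)=C\Cl)c1
F9 | step 12 | chloroethynyl aryl ether, ethylene ketal | COc1cc(CCCCCCCCCCCCCCC2=CC3(C2)OCCO3)c(OC)c(OC#CCl)c1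
F10 | step 12 | lithium aryloxyacetylide, ethylene ketal | COc1cc(CCCCCCCCCCCCCCC2=CC3(C2)OCCO3)c(OC)c(OC#C[Li])c1
F11 | step 12 | ethylene ketal of 23 | COc1cc(CCCCCCCCCCCCCCC2=CC3(C2)OCCO3)c(OC)c(OC#C)c1
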